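**Plan**

- Retrosynthesis (quinone numbering: C1 =O, C2 OMe, C3 H, C4 =O, C5 Me, C6 pentacosyl): the O-methyl group is cut first, then the C1 oxygen (para-oxidation of a resorcinol C–H). The ring of the resulting 4-methyl-5-pentacosylresorcinol is cut at C3–C4 and at C1–C6.
- This gives a C1–C2–C3 1,3-dinucleophile (diethyl 3-oxopentanedioate, with two ester helpers) and a C4–C5–C6 1,3-dielectrophile (a 2-methyl-2,3-dienoate: ester carbon = C4, methyl-bearing carbon = C5, central allene carbon = C6). The allene goes back to hexacosanoic acid by a ketene Wittig disconnection.
- Enabling feature: ring atoms C1(=O)–C2(OMe)–C3(H)–C4(=O) carry the alternating 1,3-oxygenation of an acetate-derived alkylresorcinol. C1 and C3 are therefore the two α-carbons of a 3-oxoglutarate, and C4 and C6 are an acyl carbon and a β-carbon. The annulation copies the Claisen chain-extension bond and the ring-closing bond of the presumed polyketide biosynthesis.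
- Forward: acid chloride → allenoate (the C26 acid supplies C6 plus the chain) → one-pot Michael/Dieckmann [3+3] benzannulation (the only ring) → saponification and double decarboxylation → para-quinone → O-methylation.
- Stereochemistry: the target has no stereocentre and no stereogenic double bond. The allene is used racemic and its axis vanishes on aromatisation.

Key step: step 3

Assumption: the side chain is read as the unbranched n-pentacosyl (C25) group.

**Route**

Step 1
Reactants: 1 hexacosanoic acid
Product: 2 hexacosanoyl chloride
Conditions: (COCl)2, DMF (cat.), toluene, 50 °C; evaporate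
Reagents that add atoms: oxalyl chloride, O=C(Cl)C(=O)Cl
Why: Acyl chloride formation through the chloroiminium species from DMF and oxalyl chloride should be clean on a saturated fatty acid, the by-products being gases.

Step 2
Reactants: 2 hexacosanoyl chloride; 3 ethyl 2-(triphenylphosphoranylidene)propanoate
Product: 5 ethyl 2-methyloctacosa-2,3-dienoate (racemic allene), via tetracosylketene 4 (not isolated)
Conditions: Et3N (1.1 equiv), CH2Cl2, 0 °C to rt
Reagents that add atoms: none
Why: Et3N dehydrochlorinates 2 to ketene 4, whose C=O undergoes a Wittig reaction with the stabilised ylide 3 to give the 2,3-dienoate (ketene Wittig allenoate synthesis), the carboxyl carbon of the fatty acid becoming the central allene carbon.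

Step 3
Reactants: 5 ethyl 2-methyloctacosa-2,3-dienoate; 6 diethyl 3-oxopentanedioate
Product: 8 diethyl 2,4-dihydroxy-5-methyl-6-pentacosylbenzene-1,3-dicarboxylate, via Michael adduct 7 (not isolated)
Conditions: 6, NaH (2.2 equiv), THF, 0 °C; then 5, rt to reflux; aq. HCl
Reagents that add atoms: none
Why: The sodium enolate of 6 adds through one α-carbon to the central allene carbon of 5 (Michael addition), proton transfer moves the charge to the other α-carbon, which attacks the ethyl ester of the former allenoate with loss of ethoxide (Dieckmann-type Claisen acylation), and enolisation of the resulting cyclohexadienone gives the benzene ring without an oxidant because the allene already holds the required oxidation level. The closest known reaction type is the Michael addition/Dieckmann [3+3] benzannulation of 3-oxoglutarate anions with alkynoates and allenoates, related to the base-induced self-condensation of 3-oxoglutarates to resorcinols, and the two new bonds are the Claisen bond (C3–C4) and the ring-closing bond (C1–C6) of an alkylresorcinol polyketide assembly. The only ring closes by a 6-exo-trig C-acylation of a doubly stabilised carbanion followed by aromatisation. No stereocentre is formed, and the allene axis and the alkene geometry of adduct 7 are erased on aromatisation. The step needs regiocontrol and C- over O-acylation: the donor is symmetric, the central allene carbon is the only Michael position and the ester carbon the only acyl position of 5, so methyl and chain end up adjacent with the methyl next to the new phenol carbon, while lactonisation to a 2-pyranone is reversible under the ethoxide set free and the aromatic bis-phenoxide is the thermodynamic sink. The two ester groups make both α-carbons of the three-carbon donor nucleophilic and are removed in step 4.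

Step 4
Reactants: 8 diethyl 2,4-dihydroxy-5-methyl-6-pentacosylbenzene-1,3-dicarboxylate
Product: 10 4-methyl-5-pentacosylbenzene-1,3-diol, via dicarboxylic acid 9 (not isolated)
Conditions: KOH (excess), ethylene glycol/H2O, 150 °C, argon; then aq. HCl (pH 1), 90 °C
Reagents that add atoms: none
Why: Saponification of the two salicylate-type esters and protodecarboxylation of the resulting ortho- and para-hydroxybenzoic acids through ipso protonation of the electron-rich ring (ester hydrolysis, then decarboxylation) is the classical way to strip ester helpers from 2,4-dihydroxyisophthalates, and neither the saturated chain nor the phenols should suffer in hot alkali under argon.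

Step 5
Reactants: 10 4-methyl-5-pentacosylbenzene-1,3-diol
Product: 11 2-hydroxy-5-methyl-6-pentacosyl-1,4-benzoquinone
Conditions: (KSO3)2NO (2.5 equiv), KH2PO4 (aq.), methyltrioctylammonium chloride (cat.), CH2Cl2/H2O, rt
Reagents that add atoms: potassium nitrosodisulfonate, [K+].[K+].[O-]S(=O)(=O)N([O])S(=O)(=O)[O-]
Why: In this Teuber oxidation one nitrosodisulfonate radical abstracts a phenolic hydrogen and a second adds at C6 of the resorcinol, the only hydrogen-bearing position para to a hydroxyl, so that loss of imidodisulfonate should give the single para-quinone with the other hydroxyl left as the quinone OH.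

Step 6
Reactants: 11 2-hydroxy-5-methyl-6-pentacosyl-1,4-benzoquinone
Product: 12 2-methoxy-5-methyl-6-pentacosyl-1,4-benzoquinone (target)
Conditions: MeOH/CHCl3, H2SO4 (cat.), reflux
Reagents that add atoms: methanol, CO
Why: The 2-hydroxyquinone is a vinylogous carboxylic acid, so acid-catalysed exchange with methanol (Fischer-type vinylogous esterification by addition–elimination at C2) should methylate the only hydroxyl on oxygen and avoid the C-alkylation that basic alkylation of the ambident anion could give.

**Compound list**

1 | hexacosanoic acid | CCCCCCCCCCCCCCCCCCCCCCCCCC(=O)O | starting material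
2 | hexacosanoyl chloride | CCCCCCCCCCCCCCCCCCCCCCCCCC(=O)Cl | intermediate
3 | ethyl 2-(triphenylphosphoranylidene)propanoate | CCOC(=O)C(C)=P(c1ccccc1)(c1ccccc1)c1ccccc1 | starting material
4 | tetracosylketene (hexacos-1-en-1-one) | CCCCCCCCCCCCCCCCCCCCCCCCC=C=O | intermediate
5 | ethyl 2-methyloctacosa-2,3-dienoate (racemic) | CCCCCCCCCCCCCCCCCCCCCCCCC=C=C(C)C(=O)OCC | intermediate
6 | diethyl 3-oxopentanedioate | CCOC(=O)CC(=O)CC(=O)OCC | starting material
7 | diethyl 2-(1-ethoxy-2-methyl-1-oxooctacos-2-en-3-yl)-3-oxopentanedioate (Michael adduct, alkene geometry not defined) | CCCCCCCCCCCCCCCCCCCCCCCCCC(=C(C)C(=O)OCC)C(C(=O)OCC)C(=O)CC(=O)OCC | intermediate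
8 | diethyl 2,4-dihydroxy-5-methyl-6-pentacosylbenzene-1,3-dicarboxylate | CCCCCCCCCCCCCCCCCCCCCCCCCc1c(C)c(O)c(C(=O)OCC)c(O)c1C(=O)OCC | intermediate
9 | 2,4-dihydroxy-5-methyl-6-pentacosylbenzene-1,3-dicarboxylic acid | CCCCCCCCCCCCCCCCCCCCCCCCCc1c(C)c(O)c(C(=O)O)c(O)c1C(=O)O | intermediate
10 | 4-methyl-5-pentacosylbenzene-1,3-diol | CCCCCCCCCCCCCCCCCCCCCCCCCc1cc(O)cc(O)c1C | intermediate
11 | 2-hydroxy-5-methyl-6-pentacosyl-1,4-benzoquinone | CCCCCCCCCCCCCCCCCCCCCCCCCC1=C(C)C(=O)C=C(O)C1=O | intermediate
12 | 2-methoxy-5-methyl-6-pentacosyl-1,4-benzoquinone (5-methoxy-2-methyl-3-pentacosylcyclohexa-2,5-diene-1,4-dione) | CCCCCCCCCCCCCCCCCCCCCCCCCC1=C(C)C(=O)C=C(OC)C1=O | target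

**Totals and risks**

Total step count: 6. Longest linear sequence: 6 steps (1 to 12).

Steps most likely to fail:

Step 3. The Michael adduct may close on oxygen (lactonisation to a 2-pyranone) faster than on carbon, and the allenoate may isomerise or oligomerise under base before the conjugate addition. Fallback: a classical cyclohexanedione route sets out from acid chloride 2 and comes back at resorcinol 10, bypassing steps 3 and 4. Reduction of 2 with LiAlH(O-t-Bu)3 (THF, −78 °C) would give hexacosanal F1. A Wittig reaction with 3-(triphenylphosphoranylidene)butan-2-one (toluene, reflux) would give (E)-3-methylnonacos-3-en-2-one F2. Michael addition of dimethyl malonate and Claisen closure from the methyl ketone (NaOMe, MeOH, reflux) would give methyl 5-methyl-2,4-dioxo-6-pentacosylcyclohexane-1-carboxylate F3. Saponification and decarboxylation (aq. NaOH, then HCl, heat) would give 4-methyl-5-pentacosylcyclohexane-1,3-dione F4. Dehydrogenation (Pd/C, mesitylene, reflux) would then give 10.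

Step 5. The electron-rich resorcinol and the hydroxyquinone may be over-oxidised or oxidatively coupled (attack at the position between the two hydroxyls), and phase transfer of the waxy substrate may be slow. Fallback: it sets out from resorcinol 10 and comes back at target 12, step 6 not being needed. Exhaustive O-methylation (Me2SO4, K2CO3, acetone, reflux) would give 1,5-dimethoxy-2-methyl-3-pentacosylbenzene F5. Oxidative demethylation with CrO3 in AcOH/H2O should attack the only ring C–H that is para to a methoxy group; the para-methoxy group is lost and the other is kept.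

Step 4. Saponification of the ester flanked by the long chain and a phenoxide may stay incomplete, and the resorcinol dianion may be oxidised by traces of air in hot alkali. Fallback: it sets out from allenoate 5 and comes back at resorcinol 10. The annulation of step 3 run with di-tert-butyl 3-oxopentanedioate (NaH, THF) would give di-tert-butyl 2,4-dihydroxy-5-methyl-6-pentacosylbenzene-1,3-dicarboxylate F6. CF3CO2H in CH2Cl2 at rt should remove the tert-butyl groups by alkyl–oxygen cleavage, which is insensitive to crowding at the acyl carbon; the ring is fully substituted at this stage and cannot be tert-butylated. This gives diacid 9, which should lose CO2 on warming in dioxane/aq. HCl to give 10.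

**Further compounds**

F1 | step 3 | hexacosanal | CCCCCCCCCCCCCCCCCCCCCCCCCC=O
F2 | step 3 | (E)-3-methylnonacos-3-en-2-one | CCCCCCCCCCCCCCCCCCCCCCCCC/C=C(\C)C(C)=O
F3 | step 3 | methyl 5-methyl-2,4-dioxo-6-pentacosylcyclohexane-1-carboxylate (mixture of diastereomers) | CCCCCCCCCCCCCCCCCCCCCCCCCC1C(C)C(=O)CC(=O)C1C(=O)OC
F4 | step 3 | 4-methyl-5-pentacosylcyclohexane-1,3-dione (mixture of diastereomers) | CCCCCCCCCCCCCCCCCCCCCCCCCC1CC(=O)CC(=O)C1C
F5 | step 5 | 1,5-dimethoxy-2-methyl-3-pentacosylbenzene | CCCCCCCCCCCCCCCCCCCCCCCCCc1cc(OC)cc(OC)c1C
F6 | step 4 | di-tert-butyl 2,4-dihydroxy-5-methyl-6-pentacosylbenzene-1,3-dicarboxylate | CCCCCCCCCCCCCCCCCCCCCCCCCc1c(C)c(O)c(C(=O)OC(C)(C)C)c(O)c1C(=O)OC(C)(C)C
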